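**Retrosynthetic overview** (labdane numbering)

1. The target comes from a Δ7-alkene by Mukaiyama hydration at C8. The alkene comes from a 7-en-6-one by Luche reduction and acetylation. That enone comes from a bicyclic Δ6-en-8-one by alkylative 1,3-carbonyl transposition (MeCeCl2, then pyridinium chlorochromate).
2. The bicyclic enone is opened at C4–C5, the bond that closes ring A: a tertiary cation at C4 is captured by C5, the γ-carbon of a ring-B silyl dienol ether C8(OSi)=C7–C6=C5. This is possible because C4 is the gem-dimethyl carbon (C18, C19) three methylenes (C3, C2, C1) away from quaternary C10, and because C5 is linked through C6=C7 to the C8 oxygen, the 1,3-partner of the C6 oxygen.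
3. The monocycle comes from a 5,5-disubstituted cyclohexenone and a chiral-pool iodide (C9–C11 bond, C13 bought). The cyclohexenone comes from 3-methylcyclohexenone by copper-catalysed asymmetric conjugate addition (C10) and dehydrogenation.
4. Ring order: ring B is bought; ring A is closed last. Stereorelay: C10 (catalyst) → C5 and C9 (equilibration in the key step) → C6 (hydride on the α face) → C8 (radical trapping on the α face).

Key step: step 7

Remark: labdane numbering is used throughout (ring A = C1–C5 and C10, ring B = C5–C10, side chain C11–C16, C17 on C8, C18/C19 on C4, C20 on C10); 3-methylcyclohex-2-en-1-one, 5-bromo-2-methylpent-2-ene and methyl hydrogen (R)-3-methylglutarate are taken as commercial.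

**Step 1**
Reactants: 1 3-methylcyclohex-2-en-1-one; 2 5-bromo-2-methylpent-2-ene
Product: 4 (R)-3-methyl-3-(4-methylpent-3-en-1-yl)cyclohexan-1-one, via Grignard reagent 3 (not isolated)
Conditions: 2, Mg, Et2O; then 1, Cu(OTf)2 (3 mol %), chiral C2-symmetric NHC ligand (from its imidazolinium salt, 4 mol %), Et2O, −30 °C; NH4Cl (aq)
Reagents that add atoms: none
Why: Copper-catalysed asymmetric conjugate addition of a primary alkyl Grignard reagent to a β-methyl cyclohexenone is an established route to such quaternary centres, and the chiral NHC–copper complex selects the enone face so that the future C10 is set as R (the ligand enantiomer is chosen accordingly).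

**Step 2**
Reactants: 4 (R)-3-methyl-3-(4-methylpent-3-en-1-yl)cyclohexan-1-one
Product: 5 (S)-5-methyl-5-(4-methylpent-3-en-1-yl)cyclohex-2-en-1-one
Conditions: IBX (1.5 equiv), DMSO–fluorobenzene, 70 °C
Reagents that add atoms: none
Why: IBX-mediated α,β-dehydrogenation of a ketone can only give the C6=C7 enone because the other β-carbon (C10) is quaternary, and no stereocentre is touched (the descriptor changes only through CIP priorities).

**Step 3**
Reactants: 6 methyl hydrogen (R)-3-methylglutarate
Product: 8 (S)-4-methyltetrahydro-2H-pyran-2-one, via hydroxy acid 7 (not isolated)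
Conditions: LiOH (1.0 equiv), THF–H2O, evaporate; LiBH4, THF, 50 °C; then 2 M HCl
Reagents that add atoms: none
Why: Chemoselective LiBH4 reduction of the ester in the presence of the lithium carboxylate followed by acid lactonisation should give the δ-lactone with the stereocentre untouched (R becomes S only by the priority change).

**Step 4**
Reactants: 8 (S)-4-methyltetrahydro-2H-pyran-2-one
Product: 10 methyl (R)-5-iodo-3-methylpentanoate, via silyl ester 9 (not isolated)
Conditions: NaI, TMSCl, MeCN, 60 °C; then MeOH, rt
Reagents that add atoms: sodium iodide ([Na+].[I-]); methanol (CO)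
Why: Iodotrimethylsilane made in situ cleaves the lactone by SN2 attack of iodide at the O–CH2 carbon, and acid-catalysed methanolysis of the silyl ester gives the methyl ester without touching the remote stereocentre (future C13).

**Step 5**
Reactants: 5 (S)-5-methyl-5-(4-methylpent-3-en-1-yl)cyclohex-2-en-1-one; 10 methyl (R)-5-iodo-3-methylpentanoate
Product: 11 methyl (13S)-8-oxo-17-nor-4,5-secolabda-3,6-dien-15-oate (C9 epimers)
Conditions: LiN(i-Pr)2 (LDA, 1.05 equiv), THF, −78 °C; then 10, DMPU, −78 → −30 °C; NH4Cl (aq)
Reagents that add atoms: none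
Why: Kinetic α′-deprotonation of the enone gives the cross-conjugated enolate at C9, which is alkylated by the primary iodide (SN2 enolate alkylation) to form the C9–C11 bond; the C9 configuration is left open here because it is equilibrated in step 7.

**Step 6**
Reactants: 11 methyl (13S)-8-oxo-17-nor-4,5-secolabda-3,6-dien-15-oate (C9 epimers)
Product: 13 methyl (13S)-8-(tert-butyldimethylsilyloxy)-4-chloro-17-nor-4,5-secolabda-5,7-dien-15-oate (C9 epimers), via tertiary chloride 12 (not isolated)
Conditions: HCl (g), CH2Cl2, −20 °C; N2 purge; then Et3N (3 equiv), TBSOTf (1.2 equiv), 0 °C; filtration through basic alumina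
Reagents that add atoms: hydrogen chloride (Cl); tert-butyldimethylsilyl triflate (CC(C)(C)[Si](C)(C)OS(=O)(=O)C(F)(F)F)
Why: Markovnikov hydrochlorination of the trisubstituted alkene puts the leaving group on C4, and soft enolisation (silyl triflate/amine) should give the extended silyl dienol ether by γ-deprotonation at C5 because the α′ carbon C9 is now tertiary and hindered.

**Step 7**
Reactants: 13 methyl (13S)-8-(tert-butyldimethylsilyloxy)-4-chloro-17-nor-4,5-secolabda-5,7-dien-15-oate (C9 epimers)
Product: 15 methyl (13S)-8-oxo-17-norlabd-6-en-15-oate, via kinetic epimer mixture 14 (not isolated)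
Conditions: TiCl4 (2.2 equiv), CH2Cl2, −78 → −40 °C; NaHCO3 (aq); then NaOMe (0.3 equiv), MeOH, rt
Reagents that add atoms: none
Why: TiCl4 ionises the tertiary C4–Cl bond and the tertiary cation is captured by C5, the γ-terminus of the 1-silyloxy-1,3-diene C8(OTBS)=C7–C6=C5, after which loss of TBSCl from the silyloxyallyl cation gives the Δ6-en-8-one. The closest known reaction type is the Lewis-acid SN1 tert-alkylation of silyl enol ethers and dienol ethers with tertiary alkyl chlorides (a Mukaiyama-type alkylation), here in its intramolecular, vinylogous form. Ring A is closed by the C4–C5 bond in a six-membered chair-like transition state in which the attacked C5=C6 bond lies outside the new ring (6-exo with respect to the π-nucleophile), and the gem-dimethyl quaternary carbon C4 is formed in the same event. C5 is first formed cis to the tether (kinetic 5β-H), but it is then the γ-position of the enone, so NaOMe equilibrates it through the extended dienolate to the trans-fused 5α-H isomer, which should be favoured because C1 and C4 are then both equatorial on ring B and no carbonyl at C6 presses on the C4 methyl groups; C10 is the controlling element. The same base equilibrates C9 (α′ to the C8 ketone) to the equatorial 9β chain, the epimer that also results from axial protonation of the enolate on the α face opposite the axial C10 methyl. The step needs γ-regioselectivity, which the substrate secures: C7 could only close an eight-membered ring and C9 is blocked by its alkyl group, so only C5 can reach C4.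

**Step 8**
Reactants: 15 methyl (13S)-8-oxo-17-norlabd-6-en-15-oate
Product: 16 methyl (13S)-8-hydroxylabd-6-en-15-oate (C8 epimers)
Conditions: MeLi, CeCl3, THF, −78 °C (MeCeCl2); then 15, −78 °C; NH4Cl (aq)
Reagents that add atoms: methyllithium (C[Li])
Why: Organocerium 1,2-addition brings in C17 at the hindered enone carbonyl and at −78 °C should leave the methyl ester alone; the new C8 configuration does not matter because it is erased in step 9.

**Step 9**
Reactants: 16 methyl (13S)-8-hydroxylabd-6-en-15-oate (C8 epimers)
Product: 17 methyl (13S)-6-oxolabd-7-en-15-oate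
Conditions: pyridinium chlorochromate (C5H5NH[CrO3Cl]), 4 Å MS, CH2Cl2, rt
Reagents that add atoms: pyridinium chlorochromate ([O-][Cr](=O)(=O)Cl.c1cc[nH+]cc1)
Why: Babler–Dauben oxidative transposition (chromate ester, [3,3] shift to C6, oxidation) moves the oxygen to C6 and leaves the C7=C8 alkene carrying C17, under non-basic conditions that should not epimerise C5.

**Step 10**
Reactants: 17 methyl (13S)-6-oxolabd-7-en-15-oate
Product: 18 methyl (13S)-6β-hydroxylabd-7-en-15-oate
Conditions: NaBH4, CeCl3·7H2O, MeOH, −40 °C
Reagents that add atoms: none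
Why: Luche 1,2-reduction should deliver hydride to the α face of C6 because the β face is screened by the syn-axial 10β- and 4β-methyl groups, giving the 6β-alcohol and ending any risk of C5 epimerisation.

**Step 11**
Reactants: 18 methyl (13S)-6β-hydroxylabd-7-en-15-oate
Product: 19 methyl (13S)-6β-acetoxylabd-7-en-15-oate
Conditions: Ac2O, DMAP, Et3N, CH2Cl2, rt
Reagents that add atoms: acetic anhydride (CC(=O)OC(C)=O)
Why: DMAP-catalysed acetylation of the only hydroxyl group, with no stereocentre affected.

**Step 12**
Reactants: 19 methyl (13S)-6β-acetoxylabd-7-en-15-oate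
Product: 20 methyl (13S)-6β-acetoxy-8α-hydroxylabdan-15-oate
Conditions: Mn(dpm)3 (10 mol %), PhSiH3, O2 (1 atm), i-PrOH–CH2Cl2, 0 °C → rt
Reagents that add atoms: dioxygen (O=O)
Why: Mukaiyama hydration (metal-hydride hydrogen-atom transfer) puts H on C7 and generates the tertiary C8 radical, which O2 should trap on the α face because the β face carries the syn-axial 6β-acetoxy and 10β-methyl groups, giving the 8α-hydroxy-8β-methyl carbinol.

**Compound list**

1 | 3-methylcyclohex-2-en-1-one | CC1=CC(=O)CCC1 | starting material
2 | 5-bromo-2-methylpent-2-ene | CC(C)=CCCBr | starting material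
3 | (4-methylpent-3-en-1-yl)magnesium bromide | CC(C)=CCC[Mg]Br | intermediate
4 | (R)-3-methyl-3-(4-methylpent-3-en-1-yl)cyclohexan-1-one | O=C1C[C@@](C)(CCC=C(C)C)CCC1 | intermediate
5 | (S)-5-methyl-5-(4-methylpent-3-en-1-yl)cyclohex-2-en-1-one (same spatial arrangement at the quaternary carbon as in 4; future C10) | O=C1C[C@@](C)(CCC=C(C)C)CC=C1 | intermediate
6 | methyl hydrogen (R)-3-methylglutarate [(R)-5-methoxy-3-methyl-5-oxopentanoic acid] | COC(=O)C[C@H](C)CC(=O)O | starting material
7 | (S)-5-hydroxy-3-methylpentanoic acid | OC(=O)C[C@@H](C)CCO | intermediate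
8 | (S)-4-methyltetrahydro-2H-pyran-2-one | O=C1C[C@@H](C)CCO1 | intermediate
9 | trimethylsilyl (R)-5-iodo-3-methylpentanoate | C[Si](C)(C)OC(=O)C[C@@H](C)CCI | intermediate
10 | methyl (R)-5-iodo-3-methylpentanoate | COC(=O)C[C@@H](C)CCI | intermediate
11 | methyl (13S)-8-oxo-17-nor-4,5-secolabda-3,6-dien-15-oate: enone 5 carrying the C11–C16 ester chain on C9 (C10 as in 5; both C9 epimers) | COC(=O)C[C@@H](C)CCC1C(=O)C=CC[C@]1(C)CCC=C(C)C | intermediate
12 | methyl (13S)-4-chloro-8-oxo-17-nor-4,5-secolabd-6-en-15-oate (C9 epimers) | COC(=O)C[C@@H](C)CCC1C(=O)C=CC[C@]1(C)CCCC(C)(C)Cl | intermediate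
13 | methyl (13S)-8-(tert-butyldimethylsilyloxy)-4-chloro-17-nor-4,5-secolabda-5,7-dien-15-oate (C9 epimers) | COC(=O)C[C@@H](C)CCC1C(O[Si](C)(C)C(C)(C)C)=CC=C[C@]1(C)CCCC(C)(C)Cl | intermediate
14 | methyl (13S)-8-oxo-17-norlabd-6-en-15-oate as the kinetic mixture of C5 and C9 epimers (10β-methyl fixed) | COC(=O)C[C@@H](C)CCC1C(=O)C=CC2C(C)(C)CCC[C@]12C | intermediate
15 | methyl (13S)-8-oxo-17-norlabd-6-en-15-oate (trans-fused: 5α-H, 10β-CH3; 9α-H, side chain 9β) | COC(=O)C[C@@H](C)CC[C@@H]1[C@@]2(C)CCCC(C)(C)[C@@H]2C=CC1=O | intermediate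
16 | methyl (13S)-8-hydroxylabd-6-en-15-oate (5α-H, 9α-H, 10β-CH3; C8 epimers) | COC(=O)C[C@@H](C)CC[C@@H]1[C@@]2(C)CCCC(C)(C)[C@@H]2C=CC1(C)O | intermediate
17 | methyl (13S)-6-oxolabd-7-en-15-oate | COC(=O)C[C@@H](C)CC[C@@H]1[C@@]2(C)CCCC(C)(C)[C@@H]2C(=O)C=C1C | intermediate
18 | methyl (13S)-6β-hydroxylabd-7-en-15-oate | COC(=O)C[C@@H](C)CC[C@@H]1[C@@]2(C)CCCC(C)(C)[C@@H]2[C@H](O)C=C1C | intermediate
19 | methyl (13S)-6β-acetoxylabd-7-en-15-oate | COC(=O)C[C@@H](C)CC[C@@H]1[C@@]2(C)CCCC(C)(C)[C@@H]2[C@H](OC(C)=O)C=C1C | intermediate
20 | methyl (13S)-6β-acetoxy-8α-hydroxylabdan-15-oate (CNP0113148.1) | COC(=O)C[C@@H](C)CC[C@@H]1[C@@]2(C)CCCC(C)(C)[C@@H]2[C@H](OC(C)=O)C[C@@]1(C)O | target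

**Step count**

Total step count: 12. Longest linear sequence: 10 steps (steps 1, 2, 5, 6, 7, 8, 9, 10, 11, 12); steps 3 and 4 make the side-chain iodide.

**Three steps most likely to fail**

Step 7 (key step). What may go wrong is E1 loss of HCl from the tertiary chloride together with protodesilylation of the dienol ether by the liberated acid, so that the cation is never intercepted by C5. The fallback sets out from 11. Soft enolisation without prior hydrochlorination (TBSOTf, Et3N) gives the silyl dienol ether F1, which keeps the C3=C4 alkene. Hg(OTf)2 (as its N,N-dimethylaniline complex, MeCN–CH2Cl2, −20 °C; then NaCl aq) activates that alkene electrophilically, so that C5 attacks C4 with mercury on C3 and gives the organomercurial chloride F2. Radical demercuration (Bu3SnH, AIBN) and the same NaOMe equilibration return to the route at 15.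

Step 5. What may go wrong is slow SN2 alkylation at the neopentyl-type α′ carbon C9, so that proton transfer, O-alkylation and condensation with the ester of 10 compete. The fallback sets out from 5. Condensation with 1,1-dimethylhydrazine gives the N,N-dimethylhydrazone F3. Its more nucleophilic lithium azaenolate (LiN(i-Pr)2, THF, 0 °C) is alkylated by 10 at C9 (Corey–Enders hydrazone alkylation) to give the alkylated hydrazone F4. Mild hydrolysis (CuCl2, THF–H2O, pH 7) returns to the route at 11.

Step 12. What may go wrong is poor facial selectivity when O2 traps the C8 radical, or competing reduction of that radical to the alkane. The fallback sets out from 17. Copper-catalysed conjugate borylation on the α face (B2pin2, CuCl, NaOt-Bu, Xantphos, MeOH, THF) gives the β-boryl ketone F5, which NaBO3 oxidises with retention to the β-hydroxy ketone F6. Evans–Saksena reduction (Me4NBH(OAc)3, MeCN–AcOH, −20 °C), with hydride delivered from the 8α-oxygen to the α face of C6, gives the 6β,8α-diol F7. Selective acetylation of the secondary hydroxyl (Ac2O, DMAP) returns to the route at 20.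

**Further compounds**

F1 | step 7 | methyl (13S)-8-(tert-butyldimethylsilyloxy)-17-nor-4,5-secolabda-3,5,7-trien-15-oate (C9 epimers) | COC(=O)C[C@@H](C)CCC1C(O[Si](C)(C)C(C)(C)C)=CC=C[C@]1(C)CCC=C(C)C
F2 | step 7 | methyl (13S)-3-(chloromercurio)-8-oxo-17-norlabd-6-en-15-oate (epimers at C3, C5 and C9) | COC(=O)C[C@@H](C)CCC1C(=O)C=CC2C(C)(C)C([Hg]Cl)CC[C@]12C
F3 | step 5 | (S)-5-methyl-5-(4-methylpent-3-en-1-yl)cyclohex-2-en-1-one N,N-dimethylhydrazone | CN(C)N=C1C[C@@](C)(CCC=C(C)C)CC=C1
F4 | step 5 | N,N-dimethylhydrazone of 11 (C9 epimers) | COC(=O)C[C@@H](C)CCC1C(=NN(C)C)C=CC[C@]1(C)CCC=C(C)C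
F5 | step 12 | methyl (13S)-6-oxo-8α-(4,4,5,5-tetramethyl-1,3,2-dioxaborolan-2-yl)labdan-15-oate | COC(=O)C[C@@H](C)CC[C@@H]1[C@@]2(C)CCCC(C)(C)[C@@H]2C(=O)C[C@@]1(C)B1OC(C)(C)C(C)(C)O1
F6 | step 12 | methyl (13S)-8α-hydroxy-6-oxolabdan-15-oate | COC(=O)C[C@@H](C)CC[C@@H]1[C@@]2(C)CCCC(C)(C)[C@@H]2C(=O)C[C@@]1(C)O
F7 | step 12 | methyl (13S)-6β,8α-dihydroxylabdan-15-oate | COC(=O)C[C@@H](C)CC[C@@H]1[C@@]2(C)CCCC(C)(C)[C@@H]2[C@H](O)C[C@@]1(C)O
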